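## Retrosynthetic overview

- The (Z)-feruloyl ester is cut last (carboxylate alkylation of a primary chloride) and the (E)-p-coumaroyl ester before it (Mitsunobu), leaving a chloropropyl dihydrobenzofuran diol.
- The diol comes from a trans methyl 2-aryl-2,3-dihydrobenzofuran-3-carboxylate, made by oxidative ring contraction of an (R)-flavanone: the ring A carbon C4a shifts from C4 to C3, and C2 relays its configuration to C3.
- The (R)-flavanone comes from a chromone and an aryl iodide by an enantioselective reductive conjugate arylation, the only catalyst-controlled stereocentre.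
- The chromone comes from 4-(3-chloropropyl)-2-methoxyphenol (ortho-acetylation, amide-acetal annulation). This phenol, the aryl iodide and (Z)-ferulic acid all derive from 4-iodo-2-methoxyphenol, made from 2-bromophenol.
- Ring order: the benzene rings are bought, the pyranone ring is closed in step 5 and contracted to the dihydrofuran ring in step 8.

Assumption: the SMILES is read as the (2R,3S), 2,3-trans dihydrobenzofuran carrying a Z ferulate on the propyl chain and an E p-coumarate on the C3 hydroxymethyl group.

## Route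

Step 1
Reactants: 1 2-bromophenol
Product: 2 2-methoxyphenol
Conditions: NaOMe (4 equiv), CuBr (10 mol %), MeOH/DMF, 110 °C; aq. HCl work-up
Reagents that add atoms: sodium methoxide, [Na+].[O-]C
Why: Copper-catalysed Ullmann-type methoxylation of the aryl bromide replaces Br by OMe at the same carbon, a standard conversion of bromophenols into guaiacols.

Step 2
Reactants: 2 2-methoxyphenol
Product: 3 4-iodo-2-methoxyphenol
Conditions: NaI (1.0 equiv), NaOH (1.0 equiv), aq. NaOCl (1.0 equiv, slow addition), MeOH, 0 °C; Na2S2O3/HCl work-up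
Reagents that add atoms: sodium iodide, [Na+].[I-]
Why: Electrophilic aromatic iodination of the phenoxide by hypoiodite made in situ goes para to the phenoxide oxygen, the most activated open position.

Step 3
Reactants: 3 4-iodo-2-methoxyphenol; 4 1-bromo-3-chloropropane
Product: 5 4-(3-chloropropyl)-2-methoxyphenol
Conditions: NiI2 (10 mol %), 4,4'-di-tert-butyl-2,2'-bipyridine (10 mol %), pyridine (10 mol %), Zn (2 equiv), DMA, 60 °C
Reagents that add atoms: none
Why: Nickel-catalysed reductive cross-electrophile coupling joins the aryl iodide to the bromide end of the dihalide only, because the C–Cl bond is inert under these conditions and the free phenol is tolerated.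

Step 4
Reactants: 5 4-(3-chloropropyl)-2-methoxyphenol; 6 acetic anhydride
Product: 8 1-[5-(3-chloropropyl)-2-hydroxy-3-methoxyphenyl]ethan-1-one, via aryl acetate 7 (not isolated)
Conditions: Ac2O (1.2 equiv), BF3·OEt2 (3 equiv, promoter), 85 °C, 3 h; then aq. NaOAc, 50 °C
Reagents that add atoms: none
Why: O-Acetylation followed by Lewis acid Fries rearrangement moves the acetyl group to the only free position ortho to the phenol oxygen (para is blocked), driven by the boron chelate of the ortho-hydroxy ketone.

Step 5
Reactants: 8 1-[5-(3-chloropropyl)-2-hydroxy-3-methoxyphenyl]ethan-1-one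
Product: 10 6-(3-chloropropyl)-8-methoxy-4H-chromen-4-one, via enaminone 9 (not isolated)
Conditions: Me2NCH(OMe)2 (1.5 equiv), toluene, 100 °C; concentrate; AcOH, 100 °C
Reagents that add atoms: N,N-dimethylformamide dimethyl acetal, COC(OC)N(C)C
Why: Condensation of the methyl ketone with the amide acetal gives the enaminone, and acid-promoted intramolecular oxa-Michael addition with loss of dimethylamine closes the pyranone ring (standard chromone synthesis).

Step 6
Reactants: 3 4-iodo-2-methoxyphenol
Product: 11 4-iodo-2-methoxyphenyl 2,2-dimethylpropanoate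
Conditions: t-BuCOCl (1.1 equiv), K2CO3 (1.5 equiv), acetone, rt
Reagents that add atoms: pivaloyl chloride, CC(C)(C)C(Cl)=O
Why: Phenol O-acylation installs a pivalate that shields the ring B phenol from the later trivalent iodine oxidant, weakens its donor power (less acid ionisation at C2), and is removed for free in the hydride step.

Step 7
Reactants: 10 6-(3-chloropropyl)-8-methoxy-4H-chromen-4-one; 11 4-iodo-2-methoxyphenyl 2,2-dimethylpropanoate
Product: 12 4-[(2R)-6-(3-chloropropyl)-8-methoxy-4-oxo-3,4-dihydro-2H-chromen-2-yl]-2-methoxyphenyl 2,2-dimethylpropanoate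
Conditions: Pd(OCOCF3)2 (5 mol %), (S)-t-BuPyOx [(S)-4-tert-butyl-2-(pyridin-2-yl)-4,5-dihydrooxazole] (6 mol %), HCO2Na (1.5 equiv), NH4PF6 (30 mol %), CF3CH2OH/H2O 9:1, 50 °C; 11 used at 1.3 equiv
Reagents that add atoms: none
Why: Proposed new method: an enantioselective reductive Heck reaction (formal conjugate hydroarylation) of a chromone with an aryl iodide, in which zerovalent palladium formed by formate reduction adds oxidatively to 11, the fluoroalcohol strips iodide to give the cationic PyOx aryl palladium species, this inserts the chromone C2=C3 bond with the tert-butyl group of the ligand shielding one face so that aryl delivery sets C2 as R, and the palladium enolate is protonated while formate returns divalent palladium to zerovalent palladium with loss of CO2; the closest known reactions are the PyOx-palladium conjugate addition of arylboronic acids to chromones and the reductive Heck arylation of cyclic enones with aryl halides.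

Step 8
Reactants: 12 4-[(2R)-6-(3-chloropropyl)-8-methoxy-4-oxo-3,4-dihydro-2H-chromen-2-yl]-2-methoxyphenyl 2,2-dimethylpropanoate
Product: 14 methyl (2R,3R)-5-(3-chloropropyl)-2-[4-(2,2-dimethylpropanoyloxy)-3-methoxyphenyl]-7-methoxy-2,3-dihydro-1-benzofuran-3-carboxylate, via flavanone dimethyl ketal 13 (not isolated)
Conditions: PhI(OAc)2 (1.2 equiv), conc. H2SO4 (0.3 equiv), HC(OMe)3, rt, 12 h
Reagents that add atoms: trimethyl orthoformate, COC(OC)OC
Why: Oxidative ring contraction of a flavanone with trivalent iodine, in which the enol ether from ketal 13 is attacked at C3 anti to the C2 aryl group and the electron-rich ring A carbon C4a then shifts from C4 to C3 antiperiplanar to the departing iodobenzene (1,2-aryl shift), so the untouched C2 centre dictates the trans (2R,3R) ester, which is also the thermodynamic isomer.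

Step 9
Reactants: 14 methyl (2R,3R)-5-(3-chloropropyl)-2-[4-(2,2-dimethylpropanoyloxy)-3-methoxyphenyl]-7-methoxy-2,3-dihydro-1-benzofuran-3-carboxylate
Product: 15 4-[(2R,3S)-5-(3-chloropropyl)-3-(hydroxymethyl)-7-methoxy-2,3-dihydro-1-benzofuran-2-yl]-2-methoxyphenol
Conditions: i-Bu2AlH (6 equiv), CH2Cl2, −78 to 0 °C; aq. KNaC4H4O6 work-up
Reagents that add atoms: none
Why: Hydride reduction turns the methyl ester into the primary alcohol and cleaves the aryl pivalate in the same operation, while the alkyl chloride and both stereocentres are untouched (the C3 descriptor changes from R to S only through CIP priorities).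

Step 10
Reactants: 16 4-iodophenol; 17 acrylic acid
Product: 18 (2E)-3-(4-hydroxyphenyl)prop-2-enoic acid
Conditions: Pd(OAc)2 (1 mol %), K2CO3 (3 equiv), H2O, 90 °C; aq. HCl work-up
Reagents that add atoms: none
Why: Mizoroki–Heck arylation of acrylate with syn β-hydride elimination gives the E cinnamic acid.

Step 11
Reactants: 15 4-[(2R,3S)-5-(3-chloropropyl)-3-(hydroxymethyl)-7-methoxy-2,3-dihydro-1-benzofuran-2-yl]-2-methoxyphenol; 18 (2E)-3-(4-hydroxyphenyl)prop-2-enoic acid
Product: 19 [(2R,3S)-5-(3-chloropropyl)-2-(4-hydroxy-3-methoxyphenyl)-7-methoxy-2,3-dihydro-1-benzofuran-3-yl]methyl (2E)-3-(4-hydroxyphenyl)prop-2-enoate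
Conditions: PPh3 (1.5 equiv), diisopropyl azodicarboxylate (1.5 equiv), 18 (1.3 equiv), THF, 0 °C to rt
Reagents that add atoms: none
Why: Mitsunobu esterification engages the carboxylic acid (pKa about 4.5) far faster than the phenols (pKa about 10), so the only primary alcohol is acylated without phenol protection and no stereocentre is involved.

Step 12
Reactants: 3 4-iodo-2-methoxyphenol; 20 propiolic acid
Product: 21 3-(4-hydroxy-3-methoxyphenyl)prop-2-ynoic acid
Conditions: PdCl2(PPh3)2 (5 mol %), 1,4-bis(diphenylphosphino)butane (10 mol %), DBU (3 equiv), DMSO, 35 °C; aq. HCl work-up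
Reagents that add atoms: none
Why: Copper-free Sonogashira-type coupling of the aryl iodide with the terminal alkyne at low temperature keeps the carboxylic acid in place (no decarboxylation).

Step 13
Reactants: 21 3-(4-hydroxy-3-methoxyphenyl)prop-2-ynoic acid
Product: 22 (2Z)-3-(4-hydroxy-3-methoxyphenyl)prop-2-enoic acid
Conditions: H2 (1 atm, 1.0 equiv uptake), 5% Pd/CaCO3 poisoned with Pb(OAc)2, quinoline, EtOAc, rt, dark
Reagents that add atoms: none
Why: Lindlar semihydrogenation adds H2 syn to the alkyne and stops at the Z alkene.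

Step 14
Reactants: 19 [(2R,3S)-5-(3-chloropropyl)-2-(4-hydroxy-3-methoxyphenyl)-7-methoxy-2,3-dihydro-1-benzofuran-3-yl]methyl (2E)-3-(4-hydroxyphenyl)prop-2-enoate; 22 (2Z)-3-(4-hydroxy-3-methoxyphenyl)prop-2-enoic acid
Product: 23 3-[(2R,3S)-2-(4-hydroxy-3-methoxyphenyl)-3-({[(2E)-3-(4-hydroxyphenyl)prop-2-enoyl]oxy}methyl)-7-methoxy-2,3-dihydro-1-benzofuran-5-yl]propyl (2Z)-3-(4-hydroxy-3-methoxyphenyl)prop-2-enoate
Conditions: KHCO3 (1.2 equiv), NaI (0.5 equiv), 22 (1.3 equiv), DMF, 50 °C, dark, N2
Reagents that add atoms: none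
Why: Finkelstein-assisted SN2 O-alkylation of the carboxylate esterifies the chain; bicarbonate deprotonates only the carboxylic acid, so the three phenols stay free, and nothing present can isomerise the Z alkene.

## Compound list

1 | 2-bromophenol | Oc1ccccc1Br | starting material
2 | 2-methoxyphenol | COc1ccccc1O | intermediate
3 | 4-iodo-2-methoxyphenol | COc1cc(I)ccc1O | intermediate
4 | 1-bromo-3-chloropropane | ClCCCBr | starting material
5 | 4-(3-chloropropyl)-2-methoxyphenol | COc1cc(CCCCl)ccc1O | intermediate
6 | acetic anhydride | CC(=O)OC(C)=O | starting material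
7 | 4-(3-chloropropyl)-2-methoxyphenyl acetate | COc1cc(CCCCl)ccc1OC(C)=O | intermediate
8 | 1-[5-(3-chloropropyl)-2-hydroxy-3-methoxyphenyl]ethan-1-one | COc1cc(CCCCl)cc(C(C)=O)c1O | intermediate
9 | (2E)-1-[5-(3-chloropropyl)-2-hydroxy-3-methoxyphenyl]-3-(dimethylamino)prop-2-en-1-one | CN(C)/C=C/C(=O)c1cc(CCCCl)cc(OC)c1O | intermediate
10 | 6-(3-chloropropyl)-8-methoxy-4H-chromen-4-one | COc1cc(CCCCl)cc2c(=O)ccoc12 | intermediate
11 | 4-iodo-2-methoxyphenyl 2,2-dimethylpropanoate | COc1cc(I)ccc1OC(=O)C(C)(C)C | intermediate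
12 | 4-[(2R)-6-(3-chloropropyl)-8-methoxy-4-oxo-3,4-dihydro-2H-chromen-2-yl]-2-methoxyphenyl 2,2-dimethylpropanoate | O=C1C[C@H](c2ccc(OC(=O)C(C)(C)C)c(OC)c2)Oc2c(OC)cc(CCCCl)cc21 | intermediate
13 | 4-[(2R)-6-(3-chloropropyl)-4,4,8-trimethoxy-3,4-dihydro-2H-chromen-2-yl]-2-methoxyphenyl 2,2-dimethylpropanoate | COC1(OC)C[C@H](c2ccc(OC(=O)C(C)(C)C)c(OC)c2)Oc2c(OC)cc(CCCCl)cc21 | intermediate
14 | methyl (2R,3R)-5-(3-chloropropyl)-2-[4-(2,2-dimethylpropanoyloxy)-3-methoxyphenyl]-7-methoxy-2,3-dihydro-1-benzofuran-3-carboxylate | ClCCCc1cc(OC)c2c(c1)[C@@H](C(=O)OC)[C@H](c1ccc(OC(=O)C(C)(C)C)c(OC)c1)O2 | intermediate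
15 | 4-[(2R,3S)-5-(3-chloropropyl)-3-(hydroxymethyl)-7-methoxy-2,3-dihydro-1-benzofuran-2-yl]-2-methoxyphenol | ClCCCc1cc(OC)c2c(c1)[C@@H](CO)[C@H](c1ccc(O)c(OC)c1)O2 | intermediate
16 | 4-iodophenol | Oc1ccc(I)cc1 | starting material
17 | acrylic acid | C=CC(=O)O | starting material
18 | (2E)-3-(4-hydroxyphenyl)prop-2-enoic acid | O=C(O)/C=C/c1ccc(O)cc1 | intermediate
19 | [(2R,3S)-5-(3-chloropropyl)-2-(4-hydroxy-3-methoxyphenyl)-7-methoxy-2,3-dihydro-1-benzofuran-3-yl]methyl (2E)-3-(4-hydroxyphenyl)prop-2-enoate | ClCCCc1cc(OC)c2c(c1)[C@@H](COC(=O)/C=C/c1ccc(O)cc1)[C@H](c1ccc(O)c(OC)c1)O2 | intermediate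
20 | propiolic acid | C#CC(=O)O | starting material
21 | 3-(4-hydroxy-3-methoxyphenyl)prop-2-ynoic acid | COc1cc(C#CC(=O)O)ccc1O | intermediate
22 | (2Z)-3-(4-hydroxy-3-methoxyphenyl)prop-2-enoic acid | COc1cc(/C=C\C(=O)O)ccc1O | intermediate
23 | 3-[(2R,3S)-2-(4-hydroxy-3-methoxyphenyl)-3-({[(2E)-3-(4-hydroxyphenyl)prop-2-enoyl]oxy}methyl)-7-methoxy-2,3-dihydro-1-benzofuran-5-yl]propyl (2Z)-3-(4-hydroxy-3-methoxyphenyl)prop-2-enoate | COc1cc(/C=C\C(=O)OCCCc2cc(OC)c3c(c2)[C@@H](COC(=O)/C=C/c2ccc(O)cc2)[C@H](c2ccc(O)c(OC)c2)O3)ccc1O | target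

## Step count and risks

Total step count: 14. Longest linear sequence: 10 steps (steps 1, 2, 3, 4, 5, 7, 8, 9, 11, 14).

The three steps most likely to fail:

**Step 7 (proposed new step).** The risks are hydrodeiodination of 11, conjugate reduction of 10 by palladium hydride, poor turnover of the nitrogen-ligated zerovalent palladium, and an unproven level and sense of induction. The R outcome with the S ligand is a prediction from the face selectivity of the related boronic acid additions; if a test run gives the 2S flavanone, the R ligand is used. The fallback is known chemistry and sets out from 11. Palladium-catalysed borylation (Pd(OAc)2, 2-dicyclohexylphosphino-2',4',6'-triisopropylbiphenyl, B2(OH)4, KOAc, EtOH, 80 °C) gives [4-(2,2-dimethylpropanoyloxy)-3-methoxyphenyl]boronic acid F1. The established enantioselective conjugate addition of arylboronic acids to chromones (Pd(OCOCF3)2, (S)-t-BuPyOx, NH4PF6, H2O, ClCH2CH2Cl, 60 °C) then adds F1 to chromone 10 and comes back to the route at flavanone 12.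

**Step 8.** The known side paths are 3-methoxylation and the competing shift of the ring B aryl group (isoflavone), and strong acid could erode the C2 configuration. The fallback sets out from 12 and replaces the oxidative trivalent iodine chemistry by a halide-leaving 1,2-aryl shift. CuBr2 in EtOAc/CHCl3 at reflux brominates C3 to give the trans bromo ketone 4-[(2S,3S)-3-bromo-6-(3-chloropropyl)-8-methoxy-4-oxo-3,4-dihydro-2H-chromen-2-yl]-2-methoxyphenyl 2,2-dimethylpropanoate F2. HC(OMe)3/MeOH with catalytic TsOH converts it into the dimethyl ketal 4-[(2S,3S)-3-bromo-6-(3-chloropropyl)-4,4,8-trimethoxy-3,4-dihydro-2H-chromen-2-yl]-2-methoxyphenyl 2,2-dimethylpropanoate F3. ZnBr2 in toluene at 90 °C then triggers the classical rearrangement of an α-halo ketal, with the equatorial bromide antiperiplanar to the migrating C4–C4a bond, and comes back to the route at ester 14.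

**Step 4.** The risks are acylation para to the methoxy group instead of ortho to the hydroxyl, and partial demethylation. The fallback sets out from 5 and builds the ketone by cross-coupling instead of electrophilic acylation. NBS in MeCN at 0 °C brominates ortho to the free hydroxyl to give 2-bromo-4-(3-chloropropyl)-6-methoxyphenol F4. A regioselective Heck arylation of butyl vinyl ether at its α-carbon (Pd(OAc)2, 1,3-bis(diphenylphosphino)propane, Et3N, ethylene glycol, 110 °C) gives the enol ether 2-(1-butoxyethenyl)-4-(3-chloropropyl)-6-methoxyphenol F5. Dilute aqueous HCl hydrolyses F5 and comes back to the route at ketone 8.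

Further compounds
F1 | step 7 | [4-(2,2-dimethylpropanoyloxy)-3-methoxyphenyl]boronic acid | COc1cc(B(O)O)ccc1OC(=O)C(C)(C)C
F2 | step 8 | 4-[(2S,3S)-3-bromo-6-(3-chloropropyl)-8-methoxy-4-oxo-3,4-dihydro-2H-chromen-2-yl]-2-methoxyphenyl 2,2-dimethylpropanoate | O=C1[C@@H](Br)[C@H](c2ccc(OC(=O)C(C)(C)C)c(OC)c2)Oc2c(OC)cc(CCCCl)cc21
F3 | step 8 | 4-[(2S,3S)-3-bromo-6-(3-chloropropyl)-4,4,8-trimethoxy-3,4-dihydro-2H-chromen-2-yl]-2-methoxyphenyl 2,2-dimethylpropanoate | COC1(OC)[C@@H](Br)[C@H](c2ccc(OC(=O)C(C)(C)C)c(OC)c2)Oc2c(OC)cc(CCCCl)cc21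
F4 | step 4 | 2-bromo-4-(3-chloropropyl)-6-methoxyphenol | COc1cc(CCCCl)cc(Br)c1O
F5 | step 4 | 2-(1-butoxyethenyl)-4-(3-chloropropyl)-6-methoxyphenol | CCCCOC(=C)c1cc(CCCCl)cc(OC)c1O
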